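## The problem

Target 25 is a benzophenone whose carbonyl carbon lies between four ortho substituents: a propyl group and a hydroxyl on ring A, a hydroxyl and a CH2 group on ring B. That CH2 carries ring C, a 4-hydroxy-2-pyranone bound through its C6. There is no stereocentre, so nothing has to be controlled in space. The difficulty is the crowding at the diaryl ketone, which slows acylation and acyl transfer at either aryl carbonyl, together with the placement of six oxygen functions and two carbon side arms on three rings. Five acidic hydroxyls are present, and both resorcinol rings are easily oxidised and halogenated once free. Ring C is opened by alkoxide or hydroxide and is nucleophilic at C3 and C5, so it must be made late and the phenols unveiled last. The enolisable carbons of the ring C side arm sit where an aldol condensation onto the ketone would close a naphthalene ring; only the shielding of the carbonyl by its four ortho groups holds this back. The ring B arm cannot be carried as an arylacetic ester beside a 1,3-dicarbonyl unit, because Dieckmann closure to a naphthalene-1,3-diol would follow. The feature that opens the route is ring A itself: a 5-propylresorcinol acylated at C1, between C2 (propyl) and C6 (OH), with the second hydroxyl at C4. It is the dehydrogenation product of a 4-acyl-5-propylcyclohexane-1,3-dione. Carbons C2 to C5 plus the propyl group are the seven carbons of an alk-3-en-2-one, and C1 and C6 are the α-carbon and ester carbon of an aroylacetate. The crowding that makes the ketone hard to form also makes it inert as an electrophile, which the annulation needs.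

## Retrosynthesis

25 to 24. The four aryl O–CH3 bonds are cut last. Methyl ethers are chosen because ring B arrives as its dimethyl ether in 1 and because they survive every reagent of the route. The forward step is one Lewis-acid demethylation that must spare ring C and the hindered ketone.

24 to 22, then 18 plus 19. Ring C is cut at O1–C2 and at C5–C6. The lactone bond closes from acylketene 23, released thermally from dioxinone 22. The C5–C6 bond comes from acylation of dienolate 21 of dioxinone 19 by acid 18, activated as imidazolide 20. Against an open triketo ester that would need base to lactonise, the dioxinone gives ring C under neutral heat. The precursor 18 is a plain arylacetic acid. The forward reaction must favour C-acylation over enolisation of 20.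

18 to 16 to 15. These are an oxidation-level change and a desilylation. The arm is carried as a silyl-protected 2-hydroxyethyl group because an ester would undergo Dieckmann closure in the annulation and a free alcohol would form a cyclic hemiketal with the aryl ketone.

15 to 14 to 13. The two O–CH3 bonds on ring A are cut, then two C–H bonds are restored, which turns ring A into the cyclohexane-1,3-dione 13. Methylation is inserted so that ring A is inert to the oxidant and bases used later.

13 to 9 plus 10. This is the key cut, through ring A bonds C1–C2 and C5–C6. A union of two preformed arenes at the ketone would have to overcome four ortho groups; here the ketone is already present in aroylacetate 9 and ring A grows onto it. Enone 10 supplies the propyl group and four ring carbons in one commodity reagent. The forward reaction must close by Claisen attack on the ester and not by aldol attack on the aryl ketone.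

9 to 8, then 5 plus 6. The bond between the aryl carbonyl carbon and the CH2 is cut: aldol addition of enolate 7 of methyl acetate 6 to aldehyde 5 gives 8, and oxidation gives 9. Against acylation of a malonate by the corresponding benzoic acid, addition to an aldehyde is far less sensitive to the two ortho groups.

5 to 3 to 2 to 1. The aryl–CHO bond is cut (electrophilic formylation para to a methoxy group), then the O–Si bond, and the alcohol is traced to commercial acid 1.

## Roads not taken

Alternative 1: Ring B would be cut at the bond between its ketone-bearing carbon and its methyl-bearing carbon, giving the open tetraketone A2, stored as the 4-pyranone A1. In the forward step aqueous hydroxide opens A1 to A2, the methylene next to the aryl ketone attacks the terminal acetyl carbonyl, and dehydration gives benzophenone A3.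
- Merits: the arene forms at the correct oxidation level without a dehydrogenation, the ring B phenols emerge free and distinct from the ring A ethers, and the sequence to the benzophenone core is shorter than the chosen one. In these respects it is better.
- Weak points: A2 can also close by aldol attack of its terminal methyl on the inner carbonyl, or re-close through oxygen. A3 ends in an aryl methyl group where the target needs CH2–ring C, so ring C would have to be grown by benzylic functionalisation in the presence of the equally placed benzylic CH2 of the propyl group. Ring A is not made at all and must be introduced as a hindered benzoate, by the acyl substitution that the crowding disfavours.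
- Comparison: the chosen plan carries the two-carbon handle for ring C from compound 1 and builds ring A from enone 10.

Alternative 2: Ring C would be cut at O1–C6, leading back to ynone ester A4. In the forward step the cationic monovalent gold complex (2-dicyclohexylphosphino-2',6'-dimethoxybiphenyl)gold bis(trifluoromethanesulfonyl)imide A5 activates the alkyne, the tert-butyl ester carbonyl oxygen closes 6-endo-dig, and isobutene is lost to give A6, which is compound 24 of the chosen route.
- Merits: the closure is neutral and mild, milder than the refluxing toluene and the strongly basic acylation of the chosen plan; in that respect it is better.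
- Weak points: it solves only the last ring and leaves the hindered benzophenone and ring A untouched. A4 holds a CH2 that is both benzylic and propargylic and can isomerise to an allenyl ketone. Its preparation from a benzylic electrophile ortho to the ketone is longer than the two steps from acid 18 to 24. Attack by the ketone oxygen in a 5-exo mode would give a furanone.
- Comparison: the chosen plan spends its key step on the harder problem, the crowded ketone and ring A.

Alternative 3: Ring B would be cut at C5'–C6' and C3'–C4', leading back to aroylpyranone A7 and 1,1-dimethoxyethene A8. In the forward step A7 reacts as the diene, and the bridged adduct loses CO2 and methanol to give A9, which is compound 15 of the chosen route.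
- Merits: the arene is delivered regiodefined, fully methylated and with the side arm in place, so the aromatisation and methylation steps of the chosen plan are not needed; in that respect it is better.
- Weak points: A7 needs the hindered ring A aroyl group at C5 of a 4-methoxy-2-pyranone, whereas such pyranones are acylated at C3. Ring A must still be made separately. The donor-substituted diene will need heat, under which A8 hydrolyses and polymerises, and the new bond at C6 forms next to the bulky silyloxyethyl arm.
- Comparison: the chosen plan reaches 15 from commodity reagents but pays with two functional-group steps and a donor without direct precedent in the annulation.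

Key step: step 6

Assumption: dione 13 is drawn as the trans triketone although it should exist largely as enol tautomers; its configuration has no bearing on the route.

## Route

Step 1
Reactants: 1 3,5-dimethoxyphenylacetic acid
Product: 2 2-(3,5-dimethoxyphenyl)ethanol
Conditions: BH3·THF, THF, 0 °C to rt; then H2O
Reagents that add atoms: none
Why: Borane reduction of a carboxylic acid to the primary alcohol through the acyloxyborane; the aryl methyl ethers are inert.

Step 2
Reactants: 2 2-(3,5-dimethoxyphenyl)ethanol
Product: 3 [2-(3,5-dimethoxyphenyl)ethoxy]triisopropylsilane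
Conditions: TIPSCl, imidazole, DMF, rt
Reagents that add atoms: chlorotriisopropylsilane, CC(C)[Si](Cl)(C(C)C)C(C)C
Why: Imidazole-promoted silylation of a primary alcohol. The triisopropylsilyl ether is chosen because bulky silyl ethers resist the chloroiminium reagent of step 3 and methoxide in hot methanol in step 6.

Step 3
Reactants: 3 [2-(3,5-dimethoxyphenyl)ethoxy]triisopropylsilane
Product: 5 2,4-dimethoxy-6-[2-(triisopropylsilyloxy)ethyl]benzaldehyde, via aryl iminium chloride 4 (not isolated)
Conditions: POCl3, DMF, 0 °C to rt; then aq NaOAc
Reagents that add atoms: N,N-dimethylformamide, CN(C)C=O; water, O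
Why: Vilsmeier–Haack formylation. Substitution should occur at the ring position para to one methoxy group and ortho to the other, next to the side arm, as with 3,5-dimethoxytoluene; the position between the two methoxy groups is more hindered.

Step 4
Reactants: 5 2,4-dimethoxy-6-[2-(triisopropylsilyloxy)ethyl]benzaldehyde; 6 methyl acetate
Product: 8 methyl 3-{2,4-dimethoxy-6-[2-(triisopropylsilyloxy)ethyl]phenyl}-3-hydroxypropanoate (racemic), via methyl acetate lithium enolate 7 (not isolated)
Conditions: 6, LiN(iPr)2, THF, −78 °C; then 5, −78 °C; aq NH4Cl
Reagents that add atoms: none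
Why: Aldol addition of an ester lithium enolate to a non-enolisable aldehyde, which tolerates the two ortho groups far better than acyl substitution at the benzoic acid would. The carbinol centre forms racemic without control and is removed in step 5.

Step 5
Reactants: 8 methyl 3-{2,4-dimethoxy-6-[2-(triisopropylsilyloxy)ethyl]phenyl}-3-hydroxypropanoate
Product: 9 methyl 3-{2,4-dimethoxy-6-[2-(triisopropylsilyloxy)ethyl]phenyl}-3-oxopropanoate
Conditions: Dess–Martin periodinane, NaHCO3, CH2Cl2, 0 °C to rt
Reagents that add atoms: none
Why: Dess–Martin oxidation of a secondary benzylic alcohol to the ketone. The buffered, non-acidic medium spares the silyl ether and avoids dehydration to the cinnamate.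

Step 6
Reactants: 9 methyl 3-{2,4-dimethoxy-6-[2-(triisopropylsilyloxy)ethyl]phenyl}-3-oxopropanoate; 10 (E)-hept-3-en-2-one
Product: 13 rac-(4S,5R)-4-{2,4-dimethoxy-6-[2-(triisopropylsilyloxy)ethyl]benzoyl}-5-propylcyclohexane-1,3-dione (trans racemate), via Michael adduct 11 (not isolated), via sodium dione enolate 12 (not isolated)
Conditions: NaOMe (0.2 equiv), MeOH, 0 °C to rt; then NaOMe (1.3 equiv), reflux; then aq HCl, 0 °C
Reagents that add atoms: none
Why: Proposed new method: a Michael–Claisen annulation in which an aroylacetate takes the place of the malonate used in the known synthesis of 5-alkylcyclohexane-1,3-diones from alk-3-en-2-ones, which is the closest known reaction type. The enolate of 9 adds to the β-carbon of 10 (ring A bond C1–C2) to give 11; proton transfer in methanol gives the methyl ketone enolate, which attacks the methyl ester in a 6-(enolexo)-exo-trig Claisen closure (ring A bond C5–C6) and expels methoxide, and formation of the dione enolate 12, the most acidic species present, draws the sequence forward. The selectivity needed is Claisen closure onto the ester in preference to aldol closure onto the aryl ketone, the usual course for β-keto ester donors; here that carbonyl lies between a methoxy group and the silyloxyethyl arm and bears a fully substituted α-carbon, so it is shielded from the enolate and, for the same reason, from deacylation by methoxide. Running the conjugate addition first with catalytic base consumes 10 before the product enolate forms and so prevents a second Michael addition. The two sp3 centres equilibrate through the enolisable C4 to the racemic trans pair and both vanish in step 7. The silyl ether keeps the arm from forming a hemiketal with the aryl ketone, and the arm carries no ester that could undergo Dieckmann closure.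

Step 7
Reactants: 13 rac-(4S,5R)-4-{2,4-dimethoxy-6-[2-(triisopropylsilyloxy)ethyl]benzoyl}-5-propylcyclohexane-1,3-dione
Product: 14 (2,4-dihydroxy-6-propylphenyl){2,4-dimethoxy-6-[2-(triisopropylsilyloxy)ethyl]phenyl}methanone
Conditions: I2 (0.2 equiv), DMSO, 80 °C
Reagents that add atoms: none
Why: Iodine-catalysed oxidative aromatisation with DMSO as terminal oxidant (α-iodination, loss of HI, tautomerisation, reoxidation of HI), a known way from 4-(alkoxycarbonyl)-5-alkylcyclohexane-1,3-diones to 2,4-dihydroxy-6-alkylbenzoates; the aroyl group takes the place of the ester. The catalytic amount of halogen limits nuclear iodination of the electron-rich rings.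

Step 8
Reactants: 14 (2,4-dihydroxy-6-propylphenyl){2,4-dimethoxy-6-[2-(triisopropylsilyloxy)ethyl]phenyl}methanone
Product: 15 (2,4-dimethoxy-6-propylphenyl){2,4-dimethoxy-6-[2-(triisopropylsilyloxy)ethyl]phenyl}methanone
Conditions: MeI, K2CO3, DMF, 40 °C
Reagents that add atoms: iodomethane, CI
Why: Williamson methylation of both phenols; the hydroxyl ortho to the twisted ketone is only weakly chelated and should react as well. Ring A becomes inert to the oxidant of step 10 and the bases of step 11.

Step 9
Reactants: 15 (2,4-dimethoxy-6-propylphenyl){2,4-dimethoxy-6-[2-(triisopropylsilyloxy)ethyl]phenyl}methanone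
Product: 16 [2-(2-hydroxyethyl)-4,6-dimethoxyphenyl](2,4-dimethoxy-6-propylphenyl)methanone
Conditions: Bu4NF, THF, rt
Reagents that add atoms: none
Why: Fluoride cleavage of a silyl ether; nothing else in 15 responds to fluoride.

Step 10
Reactants: 16 [2-(2-hydroxyethyl)-4,6-dimethoxyphenyl](2,4-dimethoxy-6-propylphenyl)methanone
Product: 18 2-[2-(2,4-dimethoxy-6-propylbenzoyl)-3,5-dimethoxyphenyl]acetic acid, via arylacetaldehyde 17 (not isolated)
Conditions: TEMPO (0.2 equiv), PhI(OAc)2, MeCN/H2O, rt
Reagents that add atoms: water, O
Why: Nitroxyl-catalysed oxidation with PhI(OAc)2 as terminal oxidant takes the primary alcohol through aldehyde 17 and its hydrate to the acid in one flask. Aryl methyl ethers and the hindered diaryl ketone are inert.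

Step 11
Reactants: 18 2-[2-(2,4-dimethoxy-6-propylbenzoyl)-3,5-dimethoxyphenyl]acetic acid; 19 2,2,6-trimethyl-4H-1,3-dioxin-4-one
Product: 22 6-{3-[2-(2,4-dimethoxy-6-propylbenzoyl)-3,5-dimethoxyphenyl]-2-oxopropyl}-2,2-dimethyl-4H-1,3-dioxin-4-one, via acyl imidazolide 20 (not isolated), via dioxinone lithium dienolate 21 (not isolated)
Conditions: 18, 1,1'-carbonyldiimidazole, THF, rt; separately 19, LiN(SiMe3)2 (3 equiv), THF, −78 °C; combine at −78 °C; aq NH4Cl
Reagents that add atoms: none
Why: Vinylogous Claisen condensation: the γ-carbon of the lithiated dioxinone is acylated by the acyl imidazolide, with excess dienolate because 22 is more acidic than 19. The diaryl ketone has no α-hydrogen and is too hindered to be attacked at −78 °C.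

Step 12
Reactants: 22 6-{3-[2-(2,4-dimethoxy-6-propylbenzoyl)-3,5-dimethoxyphenyl]-2-oxopropyl}-2,2-dimethyl-4H-1,3-dioxin-4-one
Product: 24 6-[2-(2,4-dimethoxy-6-propylbenzoyl)-3,5-dimethoxybenzyl]-4-hydroxy-2H-pyran-2-one, via acylketene 23 (not isolated)
Conditions: toluene, 110 °C
Reagents that add atoms: none
Why: Thermal retro-[4+2] loss of acetone gives acylketene 23, which is trapped by the enol oxygen of the side-chain ketone in a six-membered lactonisation and tautomerises to the 4-hydroxy-2-pyranone. This is the standard dioxinone route to 6-substituted 4-hydroxy-2-pyranones under neutral conditions.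

Step 13
Reactants: 24 6-[2-(2,4-dimethoxy-6-propylbenzoyl)-3,5-dimethoxybenzyl]-4-hydroxy-2H-pyran-2-one
Product: 25 6-[2-(2,4-dihydroxy-6-propylbenzoyl)-3,5-dihydroxybenzyl]-4-hydroxy-2H-pyran-2-one
Conditions: BBr3 (10 equiv), CH2Cl2, −78 °C to rt; then H2O
Reagents that add atoms: none
Why: Lewis-acid cleavage of aryl methyl ethers by BBr3; the two ethers ortho to the carbonyl go first with chelation assistance, the two para ethers on warming. The 4-hydroxy-2-pyranone ring tolerates strong acid and is held as a borate during the reaction.

## Compound list

1 | 3,5-dimethoxyphenylacetic acid | COc1cc(CC(=O)O)cc(OC)c1 | starting material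
2 | 2-(3,5-dimethoxyphenyl)ethanol | COc1cc(CCO)cc(OC)c1 | intermediate
3 | [2-(3,5-dimethoxyphenyl)ethoxy]triisopropylsilane | COc1cc(CCO[Si](C(C)C)(C(C)C)C(C)C)cc(OC)c1 | intermediate
4 | N-({2,4-dimethoxy-6-[2-(triisopropylsilyloxy)ethyl]phenyl}methylidene)-N-methylmethanaminium chloride | C[N+](C)=Cc1c(OC)cc(OC)cc1CCO[Si](C(C)C)(C(C)C)C(C)C.[Cl-] | intermediate (not isolated)
5 | 2,4-dimethoxy-6-[2-(triisopropylsilyloxy)ethyl]benzaldehyde | O=Cc1c(OC)cc(OC)cc1CCO[Si](C(C)C)(C(C)C)C(C)C | intermediate
6 | methyl acetate | COC(C)=O | starting material
7 | lithium 1-methoxyethen-1-olate (lithium enolate of methyl acetate) | [Li+].[O-]C(=C)OC | intermediate (not isolated)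
8 | methyl 3-{2,4-dimethoxy-6-[2-(triisopropylsilyloxy)ethyl]phenyl}-3-hydroxypropanoate (racemic) | COC(=O)CC(O)c1c(OC)cc(OC)cc1CCO[Si](C(C)C)(C(C)C)C(C)C | intermediate
9 | methyl 3-{2,4-dimethoxy-6-[2-(triisopropylsilyloxy)ethyl]phenyl}-3-oxopropanoate | COC(=O)CC(=O)c1c(OC)cc(OC)cc1CCO[Si](C(C)C)(C(C)C)C(C)C | intermediate
10 | (E)-hept-3-en-2-one | CCC/C=C/C(C)=O | starting material
11 | methyl 2-{2,4-dimethoxy-6-[2-(triisopropylsilyloxy)ethyl]benzoyl}-5-oxo-3-propylhexanoate (mixture of racemic diastereomers) | CCCC(CC(C)=O)C(C(=O)OC)C(=O)c1c(OC)cc(OC)cc1CCO[Si](C(C)C)(C(C)C)C(C)C | intermediate (not isolated)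
12 | sodium enolate of 13 (racemic, one enantiomer drawn) | [Na+].CCC[C@@H]1CC(=O)C=C([O-])[C@H]1C(=O)c1c(OC)cc(OC)cc1CCO[Si](C(C)C)(C(C)C)C(C)C | intermediate (not isolated)
13 | rac-(4S,5R)-4-{2,4-dimethoxy-6-[2-(triisopropylsilyloxy)ethyl]benzoyl}-5-propylcyclohexane-1,3-dione (trans; one enantiomer drawn) | CCC[C@@H]1CC(=O)CC(=O)[C@H]1C(=O)c1c(OC)cc(OC)cc1CCO[Si](C(C)C)(C(C)C)C(C)C | intermediate
14 | (2,4-dihydroxy-6-propylphenyl){2,4-dimethoxy-6-[2-(triisopropylsilyloxy)ethyl]phenyl}methanone | CCCc1cc(O)cc(O)c1C(=O)c1c(OC)cc(OC)cc1CCO[Si](C(C)C)(C(C)C)C(C)C | intermediate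
15 | (2,4-dimethoxy-6-propylphenyl){2,4-dimethoxy-6-[2-(triisopropylsilyloxy)ethyl]phenyl}methanone | CCCc1cc(OC)cc(OC)c1C(=O)c1c(OC)cc(OC)cc1CCO[Si](C(C)C)(C(C)C)C(C)C | intermediate
16 | [2-(2-hydroxyethyl)-4,6-dimethoxyphenyl](2,4-dimethoxy-6-propylphenyl)methanone | CCCc1cc(OC)cc(OC)c1C(=O)c1c(OC)cc(OC)cc1CCO | intermediate
17 | 2-[2-(2,4-dimethoxy-6-propylbenzoyl)-3,5-dimethoxyphenyl]acetaldehyde | CCCc1cc(OC)cc(OC)c1C(=O)c1c(OC)cc(OC)cc1CC=O | intermediate (not isolated)
18 | 2-[2-(2,4-dimethoxy-6-propylbenzoyl)-3,5-dimethoxyphenyl]acetic acid | CCCc1cc(OC)cc(OC)c1C(=O)c1c(OC)cc(OC)cc1CC(=O)O | intermediate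
19 | 2,2,6-trimethyl-4H-1,3-dioxin-4-one | CC1=CC(=O)OC(C)(C)O1 | starting material
20 | 2-[2-(2,4-dimethoxy-6-propylbenzoyl)-3,5-dimethoxyphenyl]-1-(1H-imidazol-1-yl)ethanone | CCCc1cc(OC)cc(OC)c1C(=O)c1c(OC)cc(OC)cc1CC(=O)n1ccnc1 | intermediate (not isolated)
21 | lithium 2,2-dimethyl-6-methylidene-6H-1,3-dioxin-4-olate (lithium dienolate of 19) | [Li+].C=C1C=C([O-])OC(C)(C)O1 | intermediate (not isolated)
22 | 6-{3-[2-(2,4-dimethoxy-6-propylbenzoyl)-3,5-dimethoxyphenyl]-2-oxopropyl}-2,2-dimethyl-4H-1,3-dioxin-4-one | CCCc1cc(OC)cc(OC)c1C(=O)c1c(OC)cc(OC)cc1CC(=O)CC1=CC(=O)OC(C)(C)O1 | intermediate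
23 | 6-[2-(2,4-dimethoxy-6-propylbenzoyl)-3,5-dimethoxyphenyl]-3,5-dioxohex-1-en-1-one | CCCc1cc(OC)cc(OC)c1C(=O)c1c(OC)cc(OC)cc1CC(=O)CC(=O)C=C=O | intermediate (not isolated)
24 | 6-[2-(2,4-dimethoxy-6-propylbenzoyl)-3,5-dimethoxybenzyl]-4-hydroxy-2H-pyran-2-one | CCCc1cc(OC)cc(OC)c1C(=O)c1c(OC)cc(OC)cc1Cc1cc(O)cc(=O)o1 | intermediate
25 | 6-[2-(2,4-dihydroxy-6-propylbenzoyl)-3,5-dihydroxybenzyl]-4-hydroxy-2H-pyran-2-one | CCCc1cc(O)cc(O)c1C(=O)c1c(O)cc(O)cc1Cc1cc(O)cc(=O)o1 | target

## Step count and least certain steps

Total: 13 steps. Longest linear sequence: 13 steps, from 1 to 25; compounds 6, 10 and 19 are purchased.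

**Step 6 (key step, proposed new method).** The closure may take the aldol course onto the aryl ketone. The Claisen closure may also stall, because the adduct rests as its stabilised β-keto ester enolate and only a small share is present as the reactive methyl ketone enolate. Deacylation by methoxide and a second conjugate addition to the product enolate are further losses. The fallback uses known chemistry, sets out from aldehyde 5 and returns at 15. Purchased 1,3-dimethoxy-5-propylbenzene is brominated with NBS in MeCN para to a methoxy group to give 2-bromo-1,5-dimethoxy-3-propylbenzene F1. Bromine–lithium exchange with n-BuLi in THF at −78 °C gives (2,4-dimethoxy-6-propylphenyl)lithium F2. Addition to 5 gives the diaryl carbinol (2,4-dimethoxy-6-propylphenyl){2,4-dimethoxy-6-[2-(triisopropylsilyloxy)ethyl]phenyl}methanol F3, and Dess–Martin oxidation gives 15. Steps 4 to 8 are bypassed and ring A is then bought instead of built.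

**Step 3.** Substitution may go in part to the position between the two methoxy groups, and the chloroiminium reagent or the HCl it releases may attack the silyl ether. The fallback sets out from 3 and returns at 5. NBS bromination para to a methoxy group gives [2-(2-bromo-3,5-dimethoxyphenyl)ethoxy]triisopropylsilane F4. Bromine–lithium exchange with n-BuLi at −78 °C gives {2,4-dimethoxy-6-[2-(triisopropylsilyloxy)ethyl]phenyl}lithium F5, and trapping with DMF gives 5. The medium is neutral, then basic, throughout.

**Step 7.** Nuclear iodination of the resorcinol as it forms, loss of the silyl group through HI, or a stalled dehydrogenation may occur. The fallback sets out from 13 and returns at 14: halogen-free catalytic dehydrogenation over Pd/C in refluxing p-cymene, a different mechanism (surface dehydrogenation in place of halogenation and elimination). It makes no new compound.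

**Step 11.** The dienolate may deprotonate the imidazolide at its benzylic CH2 instead of being acylated, and the lithium enolate of 22 may close onto the diaryl ketone by aldol addition. The fallback sets out from 16 and returns at 22. Dess–Martin oxidation gives aldehyde 17, isolated this time. Vinylogous aldol addition of dienolate 21 at −78 °C gives 6-{3-[2-(2,4-dimethoxy-6-propylbenzoyl)-3,5-dimethoxyphenyl]-2-hydroxypropyl}-2,2-dimethyl-4H-1,3-dioxin-4-one F6 (racemic). A second Dess–Martin oxidation gives 22 under neutral conditions, so no enolate of 22 is formed.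

**Step 13.** Cleavage of the two ethers para to the carbonyl may stay incomplete, and the Lewis acid may promote cyclodehydration between C5 of ring C and the ketone towards a naphthopyranone. The fallback sets out from 24 and returns at 25 in two stages. BCl3 in CH2Cl2 at −78 to 0 °C removes only the two chelated ortho ethers and gives 4-hydroxy-6-[3-hydroxy-2-(2-hydroxy-4-methoxy-6-propylbenzoyl)-5-methoxybenzyl]-2H-pyran-2-one F7. The remaining para ethers are then cleaved by SN2 demethylation with NaSEt in DMF at 100 °C with acidic work-up, where ring C is protected as its anion.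

## Further compounds

F1 | step 6 | 2-bromo-1,5-dimethoxy-3-propylbenzene | CCCc1cc(OC)cc(OC)c1Br
F2 | step 6 | (2,4-dimethoxy-6-propylphenyl)lithium | [Li]c1c(OC)cc(OC)cc1CCC
F3 | step 6 | (2,4-dimethoxy-6-propylphenyl){2,4-dimethoxy-6-[2-(triisopropylsilyloxy)ethyl]phenyl}methanol (racemic) | CCCc1cc(OC)cc(OC)c1C(O)c1c(OC)cc(OC)cc1CCO[Si](C(C)C)(C(C)C)C(C)C
F4 | step 3 | [2-(2-bromo-3,5-dimethoxyphenyl)ethoxy]triisopropylsilane | COc1cc(OC)c(Br)c(CCO[Si](C(C)C)(C(C)C)C(C)C)c1
F5 | step 3 | {2,4-dimethoxy-6-[2-(triisopropylsilyloxy)ethyl]phenyl}lithium | [Li]c1c(OC)cc(OC)cc1CCO[Si](C(C)C)(C(C)C)C(C)C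
F0 | step 7 | none | none
F6 | step 11 | 6-{3-[2-(2,4-dimethoxy-6-propylbenzoyl)-3,5-dimethoxyphenyl]-2-hydroxypropyl}-2,2-dimethyl-4H-1,3-dioxin-4-one (racemic) | CCCc1cc(OC)cc(OC)c1C(=O)c1c(OC)cc(OC)cc1CC(O)CC1=CC(=O)OC(C)(C)O1
F7 | step 13 | 4-hydroxy-6-[3-hydroxy-2-(2-hydroxy-4-methoxy-6-propylbenzoyl)-5-methoxybenzyl]-2H-pyran-2-one | CCCc1cc(OC)cc(O)c1C(=O)c1c(O)cc(OC)cc1Cc1cc(O)cc(=O)o1
A1 | alternative 1 | 2-[2-(2,4-dimethoxy-6-propylphenyl)-2-oxoethyl]-6-methyl-4H-pyran-4-one | CCCc1cc(OC)cc(OC)c1C(=O)Cc1cc(=O)cc(C)o1
A2 | alternative 1 | 1-(2,4-dimethoxy-6-propylphenyl)octane-1,3,5,7-tetraone | CCCc1cc(OC)cc(OC)c1C(=O)CC(=O)CC(=O)CC(C)=O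
A3 | alternative 1 | (2,4-dihydroxy-6-methylphenyl)(2,4-dimethoxy-6-propylphenyl)methanone | CCCc1cc(OC)cc(OC)c1C(=O)c1c(O)cc(O)cc1C
A4 | alternative 2 | tert-butyl 6-[2-(2,4-dimethoxy-6-propylbenzoyl)-3,5-dimethoxyphenyl]-3-oxohex-4-ynoate | CCCc1cc(OC)cc(OC)c1C(=O)c1c(OC)cc(OC)cc1CC#CC(=O)CC(=O)OC(C)(C)C
A5 | alternative 2 | (2-dicyclohexylphosphino-2',6'-dimethoxybiphenyl)gold bis(trifluoromethanesulfonyl)imide | COc1cccc(OC)c1-c1ccccc1[P+](C1CCCCC1)(C1CCCCC1)[Au-]N(S(=O)(=O)C(F)(F)F)S(=O)(=O)C(F)(F)F
A6 | alternative 2 | 6-[2-(2,4-dimethoxy-6-propylbenzoyl)-3,5-dimethoxybenzyl]-4-hydroxy-2H-pyran-2-one | CCCc1cc(OC)cc(OC)c1C(=O)c1c(OC)cc(OC)cc1Cc1cc(O)cc(=O)o1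
A7 | alternative 3 | 5-(2,4-dimethoxy-6-propylbenzoyl)-4-methoxy-6-[2-(triisopropylsilyloxy)ethyl]-2H-pyran-2-one | CCCc1cc(OC)cc(OC)c1C(=O)c1c(OC)cc(=O)oc1CCO[Si](C(C)C)(C(C)C)C(C)C
A8 | alternative 3 | 1,1-dimethoxyethene | C=C(OC)OC
A9 | alternative 3 | (2,4-dimethoxy-6-propylphenyl){2,4-dimethoxy-6-[2-(triisopropylsilyloxy)ethyl]phenyl}methanone | CCCc1cc(OC)cc(OC)c1C(=O)c1c(OC)cc(OC)cc1CCO[Si](C(C)C)(C(C)C)C(C)C
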